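The plan rests on cutting two neighbouring ring bonds at once, C6–C1' to the icosyl chain and C1–CO2Me, which reveals 3,5-dimethoxybenzyne. The feature used is the contiguous triad on the single benzene ring: alkyl at C6, ester carbon at C1, oxygen at C2. An alkoxy group beside an aryne bond steers a carbon nucleophile to the far aryne carbon and parks the metal next to oxygen, ready for acylation. One pot thus merges a symmetrical, commercial fluoroarene (1-fluoro-3,5-dimethoxybenzene, two equivalent C–H sites between F and OMe), icosylmagnesium bromide and methyl chloroformate into the complete skeleton. Chelation-guided removal of the O2 methyl group then gives the target.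

Key step: step 2

Remark: the target has no stereocentre and no stereogenic double bond, so only regiochemistry needs control. Ring atoms are numbered as in the target benzoate (C1 bears the ester). The fluorine-bearing carbon of the arene becomes C6, the lithiated carbon becomes C1, and the two methoxy carbons become C2 and C4.

Step 1
Reactants: 1 1-bromoicosane
Product: 2 icosylmagnesium bromide (titrated THF solution, about 0.4 M, kept near 35 °C)
Conditions: Mg turnings (1.3 equiv), iodine (one crystal), THF, 50 °C, slow addition of 1
Reagents that add atoms: magnesium, [Mg]
Why: Grignard formation by insertion of magnesium into a primary alkyl C–Br bond is routine, and slow addition at moderate dilution should limit Wurtz coupling while gentle warming keeps the waxy C20 reagent in solution.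

Step 2
Reactants: 3 1-fluoro-3,5-dimethoxybenzene; 2 icosylmagnesium bromide; 4 methyl chloroformate
Product: 8 methyl 2-icosyl-4,6-dimethoxybenzoate, via aryllithium 5 (not isolated), via dimethoxybenzyne 6 (not isolated), via arylmagnesium bromide 7 (not isolated)
Conditions: n-BuLi (1.0 equiv, titrated), THF, −78 °C, 1 h; 2 (2.0 equiv, warm THF solution), −78 °C → rt, 3 h; then cannulated into 4 (5 equiv), THF, −78 °C → rt; aq. NH4Cl
Reagents that add atoms: none
Why: Directed ortho-metalation removes the C–H flanked by F and OMe, the most acidic site of 3 and one of two positions made equivalent by symmetry, and 5 sheds LiF on warming to release aryne 6. The Grignard carbon attacks the distorted triple bond of this 3-alkoxybenzyne at the terminus remote from the neighbouring methoxy group (future C6), because the negative charge then develops at future C1 beside the inductively withdrawing, magnesium-coordinating oxygen; this is aryne carbomagnesiation, a known reaction of alkoxybenzynes made from ortho-metalated haloarenes. Arylmagnesium 7 is then acylated by the chloroformate through nucleophilic acyl substitution, and the two ortho substituents of 8 shield the new ester from a second addition. No ring is closed and no stereocentre is created. The step needs regiocontrol twice, in the lithiation (secured by the combined F/OMe activation) and in the addition (secured by the methoxy group next to the aryne). Using up all n-BuLi at −78 °C before 2 arrives, keeping 2 in excess while the aryne is released, and adding the mixture inversely into excess 4 should hold back butyl transfer, aryne self-capture and ketone formation.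

Step 3
Reactants: 8 methyl 2-icosyl-4,6-dimethoxybenzoate
Product: 10 methyl 2-hydroxy-6-icosyl-4-methoxybenzoate (target), via dichloroboron aryloxide 9 (not isolated)
Conditions: BCl3 (1.5 equiv, 1 M in CH2Cl2), CH2Cl2, −20 → 0 °C; then H2O
Reagents that add atoms: none
Why: In this chelation-directed Lewis-acid cleavage of an aryl methyl ether, BCl3 bridges the ester carbonyl and the adjacent O2 in a six-membered chelate, so chloride should remove only that methyl group while the unchelated 4-methoxy group, the hindered methyl ester and the alkyl chain stay intact at or below 0 °C.

Compound list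
1 | 1-bromoicosane | CCCCCCCCCCCCCCCCCCCCBr | starting material
2 | icosylmagnesium bromide | CCCCCCCCCCCCCCCCCCCC[Mg]Br | intermediate
3 | 1-fluoro-3,5-dimethoxybenzene | COc1cc(F)cc(OC)c1 | starting material
4 | methyl chloroformate | COC(=O)Cl | starting material
5 | (2-fluoro-4,6-dimethoxyphenyl)lithium | [Li]c1c(F)cc(OC)cc1OC | intermediate
6 | 3,5-dimethoxybenzyne (1,2-didehydro-3,5-dimethoxybenzene) | COC1=CC(OC)=CC#C1 | intermediate
7 | (2-icosyl-4,6-dimethoxyphenyl)magnesium bromide | CCCCCCCCCCCCCCCCCCCCc1cc(OC)cc(OC)c1[Mg]Br | intermediate
8 | methyl 2-icosyl-4,6-dimethoxybenzoate | CCCCCCCCCCCCCCCCCCCCc1cc(OC)cc(OC)c1C(=O)OC | intermediate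
9 | methyl 2-(dichloroboryloxy)-6-icosyl-4-methoxybenzoate | CCCCCCCCCCCCCCCCCCCCc1cc(OC)cc(OB(Cl)Cl)c1C(=O)OC | intermediate
10 | methyl 2-hydroxy-6-icosyl-4-methoxybenzoate | CCCCCCCCCCCCCCCCCCCCc1cc(OC)cc(O)c1C(=O)OC | target

Total step count: 3. Longest linear sequence: 3 steps (1 → 2 → 8 → 10).

Steps most likely to fail

1. Step 2 (key step).
- **Risk:** Part of the lithiation may occur between the two methoxy groups. The aryne may be captured by unreacted aryllithium rather than by the poorly soluble long-chain Grignard reagent. β-Hydride transfer from the Grignard reagent to the aryne and slow acylation of the hindered arylmagnesium are further risks.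
- **Fallback:** It sets out from 2 and returns at 8, and it forms the two bonds one after the other without an aryne. Kumada–Corriu coupling of 2 with purchased 1-bromo-3,5-dimethoxybenzene F1 (Ni(dppp)Cl2 cat., THF, 50 °C) should give 1-icosyl-3,5-dimethoxybenzene F2. NBS in CH2Cl2 at 0 °C should brominate ortho to the chain and para to one methoxy group, the usual site in 5-alkylresorcinol dimethyl ethers, to give 2-bromo-1-icosyl-3,5-dimethoxybenzene F3. Bromine–lithium exchange (n-BuLi, THF, −78 °C) should give (2-icosyl-4,6-dimethoxyphenyl)lithium F4, which 4 acylates to 8.

2. Step 3.
- **Risk:** Ether cleavage may be incomplete if the twisted, doubly ortho-substituted ester chelates boron poorly. On longer exposure the 4-O-methyl group may also be lost.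
- **Fallback:** It sets out from 8 and returns at 10, and it replaces selective cleavage by selective alkylation. BBr3 (excess, CH2Cl2, −78 → 0 °C) should remove both aryl methyl groups to give methyl 2,4-dihydroxy-6-icosylbenzoate F5. The 2-hydroxyl of F5 is locked in a hydrogen bond to the ester, so MeI (1.05 equiv) with K2CO3 in acetone should methylate only the free 4-hydroxyl, as is usual for orsellinate-type esters, and give 10.

3. Step 1.
- **Risk:** Initiation may be sluggish, the long-chain bromide may undergo Wurtz-type homocoupling, and the reagent may crystallise from THF, which would make its titre unreliable.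
- **Fallback:** It sets out from 1 and returns at 2, and it reaches the carbon–metal bond by halogen–metal exchange instead of insertion. Finkelstein exchange (NaI, acetone, reflux) should give 1-iodoicosane F6. Iodine–lithium exchange (t-BuLi, 2.1 equiv, Et2O–pentane, −78 °C) should give icosyllithium F7. Transmetalation with MgBr2·OEt2 (1.05 equiv) followed by dilution with THF should deliver 2.

Further compounds
F1 | step 2 | 1-bromo-3,5-dimethoxybenzene | COc1cc(Br)cc(OC)c1
F2 | step 2 | 1-icosyl-3,5-dimethoxybenzene | CCCCCCCCCCCCCCCCCCCCc1cc(OC)cc(OC)c1
F3 | step 2 | 2-bromo-1-icosyl-3,5-dimethoxybenzene | CCCCCCCCCCCCCCCCCCCCc1cc(OC)cc(OC)c1Br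
F4 | step 2 | (2-icosyl-4,6-dimethoxyphenyl)lithium | CCCCCCCCCCCCCCCCCCCCc1cc(OC)cc(OC)c1[Li]
F5 | step 3 | methyl 2,4-dihydroxy-6-icosylbenzoate | CCCCCCCCCCCCCCCCCCCCc1cc(O)cc(O)c1C(=O)OC
F6 | step 1 | 1-iodoicosane | CCCCCCCCCCCCCCCCCCCCI
F7 | step 1 | icosyllithium | CCCCCCCCCCCCCCCCCCCC[Li]
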